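The numbers in the tables stem from a simulated flask on assumed constants; the scatter is artificial.

Late times are what is asked of these flasks, so I start there.

| flask | substrate | catalyst | temperature | remark | time |
|---|---|---|---|---|---|
| red | 0.087 M | 0.26 mM (in portions, 4) | −40 °C | run made earlier; portions every 50 min |  |
| green | 0.065 M | 0.26 mM (in portions, 4) | −40 °C | run made earlier; portions every 50 min |  |
| larch | 0.13 M | 1.0 mM (in portions, 4) |  | at −40 °C throughout; the portions of catalyst follow each other after 50 min, the first at the start | 25 h |
| maple | 0.13 M | 0.26 mM (in portions, 4) |  | at −40 °C until 80 min, from then on at −10 °C; the portions of catalyst follow each other after 50 min, the first at the start | 6.0 h |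

| run | time / h | target / % | substrate / % |
|---|---|---|---|
| red | 0.250 | 3 | 83 |
| red | 0.500 | 0 | 69 |
| red | 1.00 | 4 | 45 |
| red | 2.00 | 12 | 19 |
| red | 4.00 | 17 | 3 |
| green | 0.333 | 1 | 77 |
| green | 0.833 | 7 | 54 |
| green | 1.50 | 11 | 32 |
| green | 2.50 | 15 | 15 |
| green | 4.00 | 16 | 3 |

(standard deviation of a reading: 1.5 percentage points)

* which one finishes higher in amount of target, in percent of the substrate charged ("neither" within 2 percentage points) (larch / maple / neither)
* amount of target at the end, in percent of the substrate charged, larch
* amount of target at the end, in percent of the substrate charged, maple

- the earlier runs do not show what temperature does; that part of a forecast is a guess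
- no earlier run changes the charge of catalyst; that part of a forecast is a guess

At 4.00 h red holds 3% of its substrate and 17% as target, and green holds 3% and 16%. In red, 80.0% of the charge has therefore reacted and is not target, so it left by a path I cannot see.

If substrate leaves by two first-order paths, with rate constants k to target and w the other way, then while k and w hold still the two products grow in the ratio k/w however [substrate] falls. Catalyst comes in portions here, so k may move during a run, and I therefore carry one number for a whole run on this portion schedule, the target odds: target formed per unit of substrate lost any other way, a selectivity factor. Red gives 0.213 and green 0.198, readings that agree although the charges are 0.087 M and 0.065 M. Their mean is 0.205, and I use it at 0.13 M too.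

In red and green the target path is the smaller one, so I treat it as a correction to the other and scale just that. My guess, which no run tests, is that k grows with [catalyst] and w ignores it. Larch has 3.85 times red's charge, on the same schedule and at the same temperature, and it runs far longer than red's 4.00 h. Its odds become 0.789, and if larch's substrate has all reacted and its target stays, target at the end is odds/(1+odds), or 44.1%. Maple has red's catalyst, so it gives 17.0% if warming to −10 °C at 80 min leaves the odds alone, and what warming does is a guess.

The forecast says larch, with 28% for larch and 14% for maple. Its ground for larch is “if catalyst competes with a waste path for an intermediate, its yield could rise substantially”. It names the same winner as my reckoning, but its larch figure is lower than mine.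

The flask gives larch: larch ends at 40.0% and maple at 9.03%.

    substrate + catalyst → catalyst + target (k = 1200 M⁻¹ h⁻¹, Ea = 47.0 kJ mol⁻¹)
    target → over-reaction product (k = 6.90 × 10⁻⁵ h⁻¹, Ea = 99.0 kJ mol⁻¹)
    substrate → side product (k = 0.670 h⁻¹, Ea = 72.0 kJ mol⁻¹)
    (constants at −40 °C)

Larch holds 60.0% of side product at the end, and with conversion at 100% its odds are 0.667, below my 0.789, so my larch target was 4.1 percentage points too high. Maple's odds, with its 1.04% of over-reaction product counted as target formed, are 0.112, lower than the 0.205 read from the cold runs. For a neighbour of maple charged with 0.0010 M of catalyst, scaling gives odds of 0.431 and so 30.1% of target formed; the computed flask holds 27.9% of target and 3.20% of over-reaction product.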